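**Retrosynthetic overview**
1. Target 12 ⇐ triacetate 11 by base methanolysis, so no acid ever meets the allylic alcohol.
2. Key disconnection at C2'–C3' of the side chain: 11 ⇐ arylacetaldehyde 8 + 2-bromopropene 9 by catalytic asymmetric Nozaki–Hiyama–Kishi isopropenylation. The only stereocentre is set in the C–C bond-forming step; no prenyl group is oxidised.
3. 8 ⇐ 6-allyl triacetate 6 (oxidative cleavage) ⇐ 5-O-allyl ether 4 (aromatic Claisen, C6 only, phenol trapped in situ).
4. 4 ⇐ genistein 1 + allyl alcohol 3. No ring is formed: rings A, B and C come intact with genistein.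

Assumption: genistein, a bulk commercial chemical, is taken as an allowed starting material.
Assumption: in step 5 the (R)-ligand is taken to direct addition to the Re face of 8 (Mosher ester check on the first run); if the sense is opposite, the (S)-ligand from L-valinol is used with no other change.

**Step 1**
Reactants: 1 genistein
Product: 2 7,4'-di-O-acetylgenistein
Conditions: Ac2O (2.2 equiv), pyridine, 0 °C → rt
Reagents that add atoms: acetic anhydride, CC(=O)OC(C)=O
Why: Selective O-acylation (esterification): the 5-OH is hydrogen-bonded to the C4 carbonyl and far less nucleophilic than the 7- and 4'-OH, so two equivalents of anhydride stop at the diacetate.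

**Step 2**
Reactants: 2 7,4'-di-O-acetylgenistein; 3 allyl alcohol
Product: 4 5-O-allyl-7,4'-di-O-acetylgenistein
Conditions: PPh3 (1.5 equiv), DIAD (1.5 equiv), THF, 0 °C → rt
Reagents that add atoms: none
Why: Mitsunobu etherification alkylates the remaining chelated phenol under neutral conditions, so the base-labile aryl acetates survive where a carbonate/allyl bromide alkylation would strip them.

**Step 3**
Reactants: 4 5-O-allyl-7,4'-di-O-acetylgenistein
Product: 6 6-allyl-5,7,4'-tri-O-acetylgenistein, via 6-allyl-7,4'-di-O-acetylgenistein 5 (not isolated)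
Conditions: Ac2O/PhNEt2 (1:4), NaOAc (1.5 equiv), 195 °C, sealed tube, 3 h
Reagents that add atoms: acetic anhydride, CC(=O)OC(C)=O
Why: Aromatic Claisen rearrangement ([3,3]-sigmatropic) can deliver the allyl group only to C6 because the other ortho position (C4a) is quaternary, and Ac2O/NaOAc acetylates phenol 5 as it forms, which blocks cyclisation of the ortho-hydroxyl onto the alkene and re-caps any acetate lost at this temperature.

**Step 4**
Reactants: 6 6-allyl-5,7,4'-tri-O-acetylgenistein
Product: 8 (5,7,4'-triacetoxyisoflavon-6-yl)acetaldehyde, via 6-(2,3-dihydroxypropyl)genistein triacetate 7 (not isolated)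
Conditions: OsO4 (2 mol%), NaIO4 (4 equiv), 2,6-lutidine (2 equiv), dioxane/H2O (3:1), rt; crude aldehyde used at once
Reagents that add atoms: osmium tetroxide, O=[Os](=O)(=O)=O (oxygen carrier); sodium periodate, [Na+].[O-]I(=O)(=O)=O (oxygen source that regenerates it)
Why: Lemieux–Johnson oxidative cleavage: OsO4 dihydroxylates the unhindered terminal alkene much faster than the conjugated, electron-poor C2=C3 bond of the chromone, periodate cleaves diol 7, and the fully acetylated ring A cannot form a lactol with the new aldehyde.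

**Step 5**
Reactants: 8 (5,7,4'-triacetoxyisoflavon-6-yl)acetaldehyde; 9 2-bromopropene
Product: 11 6-[(2S)-2-hydroxy-3-methylbut-3-enyl]genistein triacetate, via Zr(C5H5)2Cl alkoxide 10 (not isolated)
Conditions: 9 (3 equiv), CrCl2 (10 mol%), (R)-N-[2-(4-isopropyl-4,5-dihydrooxazol-2-yl)-6-methylphenyl]methanesulfonamide (12 mol%), proton sponge (12 mol%), NiCl2(2,9-dimethyl-1,10-phenanthroline) (2 mol%), Mn (2 equiv), Zr(C5H5)2Cl2 (1.2 equiv), LiCl (2 equiv), MeCN, rt; aq. potassium sodium tartrate
Reagents that add atoms: none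
Why: Catalytic asymmetric Nozaki–Hiyama–Kishi reaction: zerovalent nickel activates the C–Br bond and hands the isopropenyl group to chromium, and the non-basic isopropenylchromium species held by the chiral sulfonamide ligand adds to the Re face of the enolisable aldehyde to set the (S)-carbinol, while Zr(C5H5)2Cl2 releases the chromium from the product alkoxide without silylating the aldehyde and the aryl acetates and chromone stay inert.

**Step 6**
Reactants: 11 6-[(2S)-2-hydroxy-3-methylbut-3-enyl]genistein triacetate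
Product: 12 5,7-dihydroxy-6-[(2S)-2-hydroxy-3-methylbut-3-en-1-yl]-3-(4-hydroxyphenyl)-4H-chromen-4-one
Conditions: K2CO3 (3.5 equiv), MeOH, 0 °C → rt, 1 h; AcOH to pH 6
Reagents that add atoms: none
Why: Base-mediated transesterification (methanolysis) removes all three aryl acetates, and any acetate that migrated to the carbinol in step 5, without acid, so the allylic alcohol neither ionises nor cyclises onto the flanking phenols and the stereocentre is untouched.

**Compound list**
1 | genistein, 5,7-dihydroxy-3-(4-hydroxyphenyl)-4H-chromen-4-one | Oc1cc2occ(-c3ccc(O)cc3)c(=O)c2c(O)c1 | starting material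
2 | 7,4'-di-O-acetylgenistein, 4-(7-acetoxy-5-hydroxy-4-oxo-4H-chromen-3-yl)phenyl acetate | CC(=O)Oc1cc2occ(-c3ccc(OC(C)=O)cc3)c(=O)c2c(O)c1 | intermediate
3 | allyl alcohol (prop-2-en-1-ol) | C=CCO | starting material
4 | 5-O-allyl-7,4'-di-O-acetylgenistein, 4-[7-acetoxy-4-oxo-5-(prop-2-enyloxy)-4H-chromen-3-yl]phenyl acetate | C=CCOc1cc(OC(C)=O)cc2occ(-c3ccc(OC(C)=O)cc3)c(=O)c12 | intermediate
5 | 6-allyl-7,4'-di-O-acetylgenistein (free 5-OH, allyl at C6) | C=CCc1c(OC(C)=O)cc2occ(-c3ccc(OC(C)=O)cc3)c(=O)c2c1O | intermediate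
6 | 6-allyl-5,7,4'-tri-O-acetylgenistein | C=CCc1c(OC(C)=O)cc2occ(-c3ccc(OC(C)=O)cc3)c(=O)c2c1OC(C)=O | intermediate
7 | 6-(2,3-dihydroxypropyl)genistein triacetate (racemic diol) | OCC(O)Cc1c(OC(C)=O)cc2occ(-c3ccc(OC(C)=O)cc3)c(=O)c2c1OC(C)=O | intermediate
8 | (5,7,4'-triacetoxyisoflavon-6-yl)acetaldehyde, 2-[5,7-diacetoxy-3-(4-acetoxyphenyl)-4-oxo-4H-chromen-6-yl]acetaldehyde | O=CCc1c(OC(C)=O)cc2occ(-c3ccc(OC(C)=O)cc3)c(=O)c2c1OC(C)=O | intermediate
9 | 2-bromopropene | C=C(C)Br | starting material
10 | Zr(C5H5)2Cl alkoxide of 11, chlorobis(cyclopentadienyl)zirconium (S)-alkoxide | C=C(C)[C@@H]([O-])Cc1c(OC(C)=O)cc2occ(-c3ccc(OC(C)=O)cc3)c(=O)c2c1OC(C)=O.[Zr+4].[Cl-].[cH-]1cccc1.[cH-]1cccc1 | intermediate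
11 | 6-[(2S)-2-hydroxy-3-methylbut-3-enyl]genistein triacetate | C=C(C)[C@@H](O)Cc1c(OC(C)=O)cc2occ(-c3ccc(OC(C)=O)cc3)c(=O)c2c1OC(C)=O | intermediate
12 | 5,7-dihydroxy-6-[(2S)-2-hydroxy-3-methylbut-3-en-1-yl]-3-(4-hydroxyphenyl)-4H-chromen-4-one | C=C(C)[C@@H](O)Cc1c(O)cc2occ(-c3ccc(O)cc3)c(=O)c2c1O | target

**Totals**
Total step count: 6. Longest linear sequence: 6 steps (1 → 12).

**Three steps most likely to fail**

Step 5 (enantioselectivity or turnover of the asymmetric coupling on a hindered arylacetaldehyde). The fallback sets out from 8 and comes back at 11, and sets the stereocentre by reagent-controlled reduction instead of C–C bond formation. Aldehyde 8 and 9 are coupled without the chiral ligand (CrCl2 3 equiv, NiCl2 1 mol%, DMF, rt) to give racemic 6-(2-hydroxy-3-methylbut-3-enyl)genistein triacetate F1. Dess–Martin periodinane (NaHCO3, CH2Cl2, 0 °C) then gives the isopropenyl ketone 6-(3-methyl-2-oxobut-3-enyl)genistein triacetate F2. Reduction with (R)-2-methyl-CBS-oxazaborolidine (20 mol%) and catecholborane (toluene, −78 °C), with the alkenyl group as the large substituent, gives the (S)-alcohol 11.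

Step 4 (the arylacetaldehyde may enolise, lose acetate or decompose on handling). The fallback sets out from 6 and comes back at 11 without ever making an aldehyde next to the arene. Cross-metathesis of 6 with methacrolein (second-generation Hoveyda–Grubbs catalyst, CH2Cl2, 40 °C) gives (E)-2-methyl-4-(5,7,4'-triacetoxyisoflavon-6-yl)but-2-enal F3. Luche reduction (NaBH4, CeCl3·7H2O, MeOH, −40 °C) gives the (E)-allylic alcohol F4. Sharpless asymmetric epoxidation (Ti(OiPr)4, L-(+)-diethyl tartrate, t-BuOOH, 4 Å sieves, CH2Cl2, −20 °C) gives the (2S,3S)-epoxy alcohol F5. Iodination (I2, PPh3, imidazole, CH2Cl2, 0 °C) gives the (2R,3S)-epoxy iodide F6. Zn dust in EtOH/AcOH (20:1, 50 °C) opens the epoxide by reductive β-elimination; the C–O bond at the carbinol carbon is not broken, so the (S)-alcohol 11 results.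

Step 3 (thermal Claisen at 195 °C in the presence of three acyl groups). The fallback sets out from 2 and comes back at 6, replacing the sigmatropic step by halogenation and cross-coupling. Diacetate 2 is iodinated ortho to the free, chelated 5-OH (BnMe3N·ICl2, CaCO3, CH2Cl2/MeOH, rt) to give 6-iodo-7,4'-di-O-acetylgenistein F7. Stille coupling with allyltributylstannane (Pd(PPh3)4, DMF, 90 °C) gives phenol 5, here isolated. Acetylation (Ac2O, pyridine, DMAP, rt) gives 6.

**Further compounds**
F1 | step 5 | racemic 6-(2-hydroxy-3-methylbut-3-enyl)genistein triacetate | C=C(C)C(O)Cc1c(OC(C)=O)cc2occ(-c3ccc(OC(C)=O)cc3)c(=O)c2c1OC(C)=O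
F2 | step 5 | 6-(3-methyl-2-oxobut-3-enyl)genistein triacetate (isopropenyl ketone) | C=C(C)C(=O)Cc1c(OC(C)=O)cc2occ(-c3ccc(OC(C)=O)cc3)c(=O)c2c1OC(C)=O
F3 | step 4 | (E)-2-methyl-4-(5,7,4'-triacetoxyisoflavon-6-yl)but-2-enal | O=C/C(C)=C/Cc1c(OC(C)=O)cc2occ(-c3ccc(OC(C)=O)cc3)c(=O)c2c1OC(C)=O
F4 | step 4 | (E)-2-methyl-4-(5,7,4'-triacetoxyisoflavon-6-yl)but-2-en-1-ol | OC/C(C)=C/Cc1c(OC(C)=O)cc2occ(-c3ccc(OC(C)=O)cc3)c(=O)c2c1OC(C)=O
F5 | step 4 | [(2S,3S)-2-methyl-3-(5,7,4'-triacetoxyisoflavon-6-ylmethyl)oxiran-2-yl]methanol | OC[C@]1(C)O[C@H]1Cc1c(OC(C)=O)cc2occ(-c3ccc(OC(C)=O)cc3)c(=O)c2c1OC(C)=O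
F6 | step 4 | (2R,3S)-2-(iodomethyl)-2-methyl-3-(5,7,4'-triacetoxyisoflavon-6-ylmethyl)oxirane | IC[C@]1(C)O[C@H]1Cc1c(OC(C)=O)cc2occ(-c3ccc(OC(C)=O)cc3)c(=O)c2c1OC(C)=O
F7 | step 3 | 6-iodo-7,4'-di-O-acetylgenistein | CC(=O)Oc1cc2occ(-c3ccc(OC(C)=O)cc3)c(=O)c2c(O)c1I
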